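**Strategy.** The decalin is disconnected at C6–C7 and C5–C10 (labdane numbering). An intramolecular Diels–Alder reaction of an acyclic, enantiopure triene closes rings A and B in one operation and sets C5 and C10: a tetrasubstituted 2-(silylmethyl)diene (C7=C8–C9=C10) is tethered through C1–C3 to quaternary C4, which carries an (E)-sulfonylvinyl dienophile (C5=C6). The step exploits ring B, whose exocyclic C8=C17 methylene lies beside quaternary C10: the C8=C9 allylsilane left by the cycloaddition is protonated at C9 to unveil the methylene and the C9 stereocentre. C3 and C4 come from an Evans aldol and a Fráter–Seebach vinylation; a Sharpless epoxidation finishes the side chain.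

Key step: step 11

Assumption: labdane numbering (C1–C20) is used for all atom labels; enynol 1, imide 14 and the named reagents are taken as purchasable.

Step 1
Reactants: 1 (2E)-3-methylpent-2-en-4-yn-1-ol
Product: 2 tert-butyldiphenylsilyl ether of 1
Conditions: TBDPSCl, imidazole, DMF, 0 °C to rt
Reagents that add atoms: tert-butyl(chloro)diphenylsilane, CC(C)(C)[Si](Cl)(c1ccccc1)c1ccccc1
Why: Silylation of the primary allylic alcohol gives a protecting group that should survive the organometallic, basic, thermal and mildly acidic steps up to step 14.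

Step 2
Reactants: 2 enyne silyl ether
Product: 3 tert-butyl{[(2E)-3-methylpenta-2,4-dien-1-yl]oxy}diphenylsilane
Conditions: H2 (1 atm), Pd/CaCO3 poisoned with Pb(OAc)2, quinoline, hexane–EtOAc, rt
Reagents that add atoms: none
Why: Lindlar semihydrogenation reduces the terminal alkyne to a vinyl group and should leave the trisubstituted (E)-alkene untouched.

Step 3
Reactants: 4 3-chloropropan-1-ol; 5 methyl but-2-ynoate
Product: 8 methyl (2Z)-6-hydroxy-2-iodo-3-methylhex-2-enoate, via Normant Grignard reagent 6 (not isolated), via alkenylcopper adduct 7 (not isolated)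
Conditions: 4, i-PrMgCl, THF, −20 °C; Mg, reflux; CuBr·SMe2, −40 °C; 5, −78 °C; I2, −78 to 0 °C
Reagents that add atoms: iodine, II
Why: Syn-carbocupration of the ynoate places the C1–C3 chain and copper cis on C10=C9, and iodinolysis with retention gives the (Z)-α-iodoenoate, which fixes the later tetrasubstituted alkene geometry.

Step 4
Reactants: 3 silyloxy diene; 8 iodoenoate
Product: 10 methyl (2E)-2-[(3E)-5-(TBDPS-oxy)-3-methylpent-3-en-1-yl]-6-hydroxy-3-methylhex-2-enoate, via B-alkyl-9-BBN 9 (not isolated)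
Conditions: 3, 9-BBN-H, THF, 0 °C to rt; then 8, Pd(dppf)Cl2, AsPh3, Cs2CO3, DMF–H2O, rt to 45 °C
Reagents that add atoms: none
Why: In this B-alkyl Suzuki–Miyaura coupling 9-BBN hydroborates the terminal vinyl group anti-Markovnikov and the alkylborane couples with the vinyl iodide with retention, so the side chain (C11) ends up cis to the C1–C3 chain.

Step 5
Reactants: 10 tetrasubstituted enoate
Product: 12 (4E)-4-methyl-6-methylidene-5-(side chain)-7-(trimethylsilyl)hept-4-en-1-ol, via bis(silylmethyl) carbinol 11 (not isolated)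
Conditions: Me3SiCH2MgCl (5 equiv), CeCl3, THF, −78 °C to rt; then SiO2, CH2Cl2, rt
Reagents that add atoms: (trimethylsilyl)methylmagnesium chloride, C[Si](C)(C)C[Mg]Cl
Why: Cerium-mediated double addition to the ester followed by Peterson elimination (Bunnelle–Narayanan allylsilane synthesis) turns CO2Me into the C8(=C7H2)–C17H2SiMe3 unit, with the free hydroxyl carried as its alkoxide.

Step 6
Reactants: 12 dienyl alcohol
Product: 13 corresponding aldehyde (C3 = CHO)
Conditions: Dess–Martin periodinane, NaHCO3, CH2Cl2, 0 °C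
Reagents that add atoms: none
Why: Buffered Dess–Martin oxidation of the primary alcohol should be tolerated by the acid-sensitive allylsilane diene.

Step 7
Reactants: 14 (4S)-4-benzyl-3-propanoyl-1,3-oxazolidin-2-one; 13 aldehyde
Product: 16 Evans syn-aldol adduct (2S,3R), via dibutylboron enolate 15 (not isolated)
Conditions: 14, Bu2BOTf, i-Pr2NEt, CH2Cl2, −78 to 0 °C; then 13, −78 to 0 °C; H2O2, MeOH, pH 7 buffer
Reagents that add atoms: none
Why: The Evans syn-aldol reaction proceeds through the (Z)-boron enolate in a Zimmerman–Traxler transition state, and the (S)-benzyl auxiliary sets C3 as R (C4 is re-set in step 9).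

Step 8
Reactants: 16 aldol imide
Product: 17 methyl (2S,3R)-β-hydroxy-α-methyl ester
Conditions: NaOMe (0.3 equiv), MeOH–CH2Cl2, 0 °C
Reagents that add atoms: methanol, CO
Why: Methoxide-catalysed transesterification releases the auxiliary and gives the methyl ester (future C19), and any epimerisation at C4 is harmless because this centre is enolised in the next step.

Step 9
Reactants: 17 β-hydroxy ester
Product: 19 methyl (2R,3R)-3-hydroxy-2-methyl-2-[(E)-2-(phenylsulfonyl)ethenyl] ester, via dilithium alkoxide–enolate 18 (not isolated)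
Conditions: LiN(i-Pr)2 (2.2 equiv), THF, −78 to −30 °C; then (E)-PhSO2CH=CHSO2Ph, −78 °C
Reagents that add atoms: (E)-1,2-bis(phenylsulfonyl)ethene, O=S(=O)(/C=C/S(=O)(=O)c1ccccc1)c1ccccc1
Why: In this Fráter–Seebach reaction the chelated dianion adds to the bis-sulfone on the face anti to the C2 chain and expels sulfinate (conjugate addition–elimination), which should create quaternary C4 (R) and the (E)-vinyl sulfone C5=C6.

Step 10
Reactants: 19 hydroxy vinyl sulfone
Product: 20 3-acetate (Diels–Alder precursor)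
Conditions: Ac2O, DMAP, Et3N, CH2Cl2, rt
Reagents that add atoms: acetic anhydride, CC(=O)OC(C)=O
Why: DMAP-catalysed acetylation of the hindered secondary alcohol installs the final C3 acetate, which cannot eliminate because C4 carries no hydrogen.

Step 11
Reactants: 20 triene
Product: 21 trans-fused cycloadduct (rings A and B; C8=C9 allylsilane; 6α-sulfone)
Conditions: toluene (0.01 M), BHT, 140 °C, sealed tube
Reagents that add atoms: none
Why: This is a thermal intramolecular Diels–Alder reaction, a concerted but asynchronous [4+2] cycloaddition of the electron-rich silylmethyl diene (C7=C8–C9=C10) to the sulfone-activated alkene C5=C6, and its closest precedents are cyclisations of 1,7,9-decatrienes with a terminal sulfonyl or ester activating group. Ring B closes as a cyclohexene through the new C6–C7 and C5–C10 bonds, and ring A closes in the fused mode through the same C5–C10 bond across the four-atom tether C1–C4, the bridged regiochemistry being excluded by tether length. Trans fusion (5α-H, 10β-CH3) should follow from the transition state with the tether exo and the sulfone endo, because the alternative places quaternary C4 under the C9 side chain. π-Facial selectivity is controlled by C4, since in the chair-like tether the ester takes the pseudo-axial position syn to the C10 methyl and the C4 methyl the pseudo-equatorial one, which avoids a methyl–methyl 1,3-diaxial contact. The step needs reactivity below the temperature at which 1,5-hydrogen shift of the cis-methyl diene sets in, which the sulfone (LUMO lowering) and quaternary C4 (Thorpe–Ingold effect) are meant to secure, and the C6 stereocentre is transient.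

Step 12
Reactants: 21 cyclic allylsilane
Product: 22 8(17)-exocyclic alkene with 9α-H
Conditions: TsOH·H2O (0.2 equiv), H2O-saturated CH2Cl2, 0 °C
Reagents that add atoms: none
Why: Protodesilylation of the allylsilane (SE2′) should protonate C9 from the α-face, axial and anti to the C10 methyl, and loss of silicon then gives the C8=C17 methylene with the side chain equatorial.

Step 13
Reactants: 22 6α-sulfone
Product: 23 methyl 3α-acetoxy-15-(TBDPS-oxy)labda-8(17),13E-dien-19-oate
Conditions: SmI2, HMPA, THF–MeOH, −20 °C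
Reagents that add atoms: none
Why: Reductive desulfonylation by electron transfer from SmI2, C–S cleavage and protonation removes the activating group and leaves C6 as CH2, while esters, acetate and silyl ether are inert.

Step 14
Reactants: 23 silyl ether
Product: 24 methyl 3α-acetoxy-15-hydroxylabda-8(17),13E-dien-19-oate
Conditions: Bu4NF, AcOH, THF, rt
Reagents that add atoms: none
Why: Fluoride-mediated desilylation buffered with acetic acid frees the allylic alcohol without touching the hindered acetate.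

Step 15
Reactants: 24 (E)-allylic alcohol
Product: 25 (13R,14R)-13,14-epoxy-15-ol
Conditions: Ti(OiPr)4 (10 mol %), D-(−)-diethyl tartrate (12 mol %), t-BuOOH, 4 Å sieves, CH2Cl2, −20 °C
Reagents that add atoms: tert-butyl hydroperoxide, CC(C)(C)OO
Why: The Sharpless asymmetric epoxidation with the D-(−)-tartrate catalyst should deliver oxygen to the face that gives the (13R,14R)-epoxy alcohol (the enantiomeric sense to geraniol with L-(+)-tartrate) and ignores the non-allylic C8=C17 alkene.

Step 16
Reactants: 25 epoxy alcohol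
Product: 26 target epoxy aldehyde
Conditions: Dess–Martin periodinane, NaHCO3, CH2Cl2, 0 °C
Reagents that add atoms: none
Why: Buffered Dess–Martin oxidation converts the primary epoxy alcohol into the (13R,14S)-epoxy aldehyde without epimerisation or epoxide opening (the descriptor at C14 changes only through CIP priorities).

**Compound list**

1 | (2E)-3-methylpent-2-en-4-yn-1-ol | C#C/C(C)=C/CO | starting material
2 | tert-butyl{[(2E)-3-methylpent-2-en-4-yn-1-yl]oxy}diphenylsilane | C#C/C(C)=C/CO[Si](c1ccccc1)(c1ccccc1)C(C)(C)C | intermediate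
3 | tert-butyl{[(2E)-3-methylpenta-2,4-dien-1-yl]oxy}diphenylsilane | C=C/C(C)=C/CO[Si](c1ccccc1)(c1ccccc1)C(C)(C)C | intermediate
4 | 3-chloropropan-1-ol | OCCCCl | starting material
5 | methyl but-2-ynoate | CC#CC(=O)OC | starting material
6 | chloromagnesium 3-(chloromagnesio)propan-1-olate (Normant Grignard reagent) | Cl[Mg]OCCC[Mg]Cl | intermediate
7 | {(1Z)-5-[(chloromagnesio)oxy]-1-(methoxycarbonyl)-2-methylpent-1-en-1-yl}copper | COC(=O)/C([Cu])=C(\C)CCCO[Mg]Cl | intermediate
8 | methyl (2Z)-6-hydroxy-2-iodo-3-methylhex-2-enoate | COC(=O)/C(I)=C(\C)CCCO | intermediate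
9 | 9-[(3E)-5-{[tert-butyl(diphenyl)silyl]oxy}-3-methylpent-3-en-1-yl]-9-borabicyclo[3.3.1]nonane | C1CC2CCCC(C1)B2CC/C(C)=C/CO[Si](c1ccccc1)(c1ccccc1)C(C)(C)C | intermediate
10 | methyl (2E)-2-[(3E)-5-{[tert-butyl(diphenyl)silyl]oxy}-3-methylpent-3-en-1-yl]-6-hydroxy-3-methylhex-2-enoate | COC(=O)/C(CC/C(C)=C/CO[Si](c1ccccc1)(c1ccccc1)C(C)(C)C)=C(\C)CCCO | intermediate
11 | (4E)-5-[(3E)-5-{[tert-butyl(diphenyl)silyl]oxy}-3-methylpent-3-en-1-yl]-4-methyl-7-(trimethylsilyl)-6-[(trimethylsilyl)methyl]hept-4-ene-1,6-diol | C[Si](C)(C)CC(O)(C[Si](C)(C)C)/C(CC/C(C)=C/CO[Si](c1ccccc1)(c1ccccc1)C(C)(C)C)=C(\C)CCCO | intermediate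
12 | (4E)-5-[(3E)-5-{[tert-butyl(diphenyl)silyl]oxy}-3-methylpent-3-en-1-yl]-4-methyl-6-methylidene-7-(trimethylsilyl)hept-4-en-1-ol | C[Si](C)(C)CC(=C)/C(CC/C(C)=C/CO[Si](c1ccccc1)(c1ccccc1)C(C)(C)C)=C(\C)CCCO | intermediate
13 | (4E)-5-[(3E)-5-{[tert-butyl(diphenyl)silyl]oxy}-3-methylpent-3-en-1-yl]-4-methyl-6-methylidene-7-(trimethylsilyl)hept-4-enal | C[Si](C)(C)CC(=C)/C(CC/C(C)=C/CO[Si](c1ccccc1)(c1ccccc1)C(C)(C)C)=C(\C)CCC=O | intermediate
14 | (4S)-4-benzyl-3-propanoyl-1,3-oxazolidin-2-one | CCC(=O)N1[C@@H](Cc2ccccc2)COC1=O | starting material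
15 | (Z)-dibutylboron enolate of 14 | C/C=C(\OB(CCCC)CCCC)N1[C@@H](Cc2ccccc2)COC1=O | intermediate
16 | (4S)-4-benzyl-3-[(2S,3R,6E)-7-[(3E)-5-{[tert-butyl(diphenyl)silyl]oxy}-3-methylpent-3-en-1-yl]-3-hydroxy-2,6-dimethyl-8-methylidene-9-(trimethylsilyl)non-6-enoyl]-1,3-oxazolidin-2-one | C[Si](C)(C)CC(=C)/C(CC/C(C)=C/CO[Si](c1ccccc1)(c1ccccc1)C(C)(C)C)=C(\C)CC[C@@H](O)[C@H](C)C(=O)N1[C@@H](Cc2ccccc2)COC1=O | intermediate
17 | methyl (2S,3R,6E)-7-[(3E)-5-{[tert-butyl(diphenyl)silyl]oxy}-3-methylpent-3-en-1-yl]-3-hydroxy-2,6-dimethyl-8-methylidene-9-(trimethylsilyl)non-6-enoate | C[Si](C)(C)CC(=C)/C(CC/C(C)=C/CO[Si](c1ccccc1)(c1ccccc1)C(C)(C)C)=C(\C)CC[C@@H](O)[C@H](C)C(=O)OC | intermediate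
18 | dilithium alkoxide–enolate of 17 | C[Si](C)(C)CC(=C)/C(CC/C(C)=C/CO[Si](c1ccccc1)(c1ccccc1)C(C)(C)C)=C(\C)CC[C@@H](O[Li])C(C)=C(OC)O[Li] | intermediate
19 | methyl (2R,3R,6E)-7-[(3E)-5-{[tert-butyl(diphenyl)silyl]oxy}-3-methylpent-3-en-1-yl]-3-hydroxy-2,6-dimethyl-8-methylidene-2-[(E)-2-(phenylsulfonyl)ethenyl]-9-(trimethylsilyl)non-6-enoate | C[Si](C)(C)CC(=C)/C(CC/C(C)=C/CO[Si](c1ccccc1)(c1ccccc1)C(C)(C)C)=C(\C)CC[C@@H](O)[C@](/C=C/S(=O)(=O)c1ccccc1)(C)C(=O)OC | intermediate
20 | methyl (2R,3R,6E)-3-acetoxy-7-[(3E)-5-{[tert-butyl(diphenyl)silyl]oxy}-3-methylpent-3-en-1-yl]-2,6-dimethyl-8-methylidene-2-[(E)-2-(phenylsulfonyl)ethenyl]-9-(trimethylsilyl)non-6-enoate | C[Si](C)(C)CC(=C)/C(CC/C(C)=C/CO[Si](c1ccccc1)(c1ccccc1)C(C)(C)C)=C(\C)CC[C@@H](OC(C)=O)[C@](/C=C/S(=O)(=O)c1ccccc1)(C)C(=O)OC | intermediate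
21 | methyl 3α-acetoxy-15-[(tert-butyldiphenylsilyl)oxy]-6α-(phenylsulfonyl)-17-(trimethylsilyl)labda-8,13E-dien-19-oate (5α-H, 10β-CH3, 4α-CH3, 4β-CO2CH3) | C[Si](C)(C)CC1=C(CC/C(C)=C/CO[Si](c2ccccc2)(c2ccccc2)C(C)(C)C)[C@@]3(C)CC[C@@H](OC(C)=O)[C@](C)(C(=O)OC)[C@@H]3[C@@H](S(=O)(=O)c2ccccc2)C1 | intermediate
22 | methyl 3α-acetoxy-15-[(tert-butyldiphenylsilyl)oxy]-6α-(phenylsulfonyl)labda-8(17),13E-dien-19-oate (9α-H) | C=C1C[C@H](S(=O)(=O)c2ccccc2)[C@@H]2[C@](C)(CC[C@@H](OC(C)=O)[C@]2(C)C(=O)OC)[C@H]1CC/C(C)=C/CO[Si](c1ccccc1)(c1ccccc1)C(C)(C)C | intermediate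
23 | methyl 3α-acetoxy-15-[(tert-butyldiphenylsilyl)oxy]labda-8(17),13E-dien-19-oate | C=C1CC[C@@H]2[C@](C)(CC[C@@H](OC(C)=O)[C@]2(C)C(=O)OC)[C@H]1CC/C(C)=C/CO[Si](c1ccccc1)(c1ccccc1)C(C)(C)C | intermediate
24 | methyl 3α-acetoxy-15-hydroxylabda-8(17),13E-dien-19-oate | C=C1CC[C@@H]2[C@](C)(CC[C@@H](OC(C)=O)[C@]2(C)C(=O)OC)[C@H]1CC/C(C)=C/CO | intermediate
25 | methyl (13R,14R)-3α-acetoxy-13,14-epoxy-15-hydroxylabd-8(17)-en-19-oate | C=C1CC[C@@H]2[C@](C)(CC[C@@H](OC(C)=O)[C@]2(C)C(=O)OC)[C@H]1CC[C@@]1(C)O[C@@H]1CO | intermediate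
26 | methyl (13R,14S)-3α-acetoxy-13,14-epoxy-15-oxolabd-8(17)-en-19-oate (CNP0145900.1) | C=C1CC[C@@H]2[C@](C)(CC[C@@H](OC(C)=O)[C@]2(C)C(=O)OC)[C@H]1CC[C@@]1(C)O[C@@H]1C=O | target

**Step count.** Total: 16 steps. Longest linear sequence: 15 steps (steps 1, 2 and 4–16, from enynol 1).

**Steps most likely to fail**

Step 11 (intramolecular Diels–Alder). The cycloaddition may show poor π-facial or exo/endo discrimination, because the tether carries a pseudo-axial acetoxy group next to quaternary C4. It may also be too slow, with the hindered diene drifting into 1,5-hydrogen shift.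

Step 9 (Fráter–Seebach sulfonylvinylation). The dianion may undergo O-vinylation at the alkoxide, a second Michael addition to the product, or retro-aldol cleavage. The fallback sets out from 17 and returns at 19. The same dianion is C-formylated with ethyl formate, again anti to the C2 chain, to give the α-formyl β-hydroxy ester F1. A Horner–Wadsworth–Emmons olefination with diethyl [(phenylsulfonyl)methyl]phosphonate (LiCl, DBU, MeCN) then builds the (E)-vinyl sulfone of 19.

Step 5 (ester to allylsilane). The second addition to the hindered tetrasubstituted enoate may stall, or the product may lose silicon during the Peterson elimination. The fallback sets out from 10 and returns at 12. Aminolysis with Me(MeO)NH·HCl and AlMe3 gives the Weinreb amide F2. A single addition of Me3SiCH2MgCl gives the α-silyl ketone F3. Wittig methylenation with Ph3P=CH2 (excess, THF) then gives 12 without an elimination step.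

Further compounds
F1 | step 9 | methyl (2S,3R,6E)-7-[(3E)-5-{[tert-butyl(diphenyl)silyl]oxy}-3-methylpent-3-en-1-yl]-2-formyl-3-hydroxy-2,6-dimethyl-8-methylidene-9-(trimethylsilyl)non-6-enoate | C[Si](C)(C)CC(=C)/C(CC/C(C)=C/CO[Si](c1ccccc1)(c1ccccc1)C(C)(C)C)=C(\C)CC[C@@H](O)[C@](C=O)(C)C(=O)OC
F2 | step 5 | (2E)-2-[(3E)-5-{[tert-butyl(diphenyl)silyl]oxy}-3-methylpent-3-en-1-yl]-6-hydroxy-N-methoxy-N,3-dimethylhex-2-enamide | CON(C)C(=O)/C(CC/C(C)=C/CO[Si](c1ccccc1)(c1ccccc1)C(C)(C)C)=C(\C)CCCO
F3 | step 5 | (3E)-3-[(3E)-5-{[tert-butyl(diphenyl)silyl]oxy}-3-methylpent-3-en-1-yl]-7-hydroxy-4-methyl-1-(trimethylsilyl)hept-3-en-2-one | C[Si](C)(C)CC(=O)/C(CC/C(C)=C/CO[Si](c1ccccc1)(c1ccccc1)C(C)(C)C)=C(\C)CCCO
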